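## Structural features

The target is a tetracyclic labdane. A trans-decalin (rings A and B, C1–C10) carries at C9 a spiro-fused oxolane (ring C: O, C9, C11, C12, C13), and C13 is in turn the spiro atom of a γ-lactone (ring D: C13, C14, C15(=O), O, C16). There are six stereocentres. C8, C9 and C10 are contiguous and C9 and C10 are fully substituted; C5 and C6 adjoin them across ring B; C13 stands alone, 1,3 to C9 through the ether oxygen. The pattern is 10β-methyl, 9α-oxygen, 8α-methyl (equatorial, syn to the oxygen), 5α-hydrogen and an axial 6β-acetate that is 1,3-diaxial to the C10 and C4β methyl groups. At C13 the CH2C(=O) arm faces C8 and the CH2O arm faces C10. Fragile points: the C13–O bond is β to the lactone carbonyl, so base can open ring C by a retro-oxa-Michael reaction; both ether carbons are tertiary, so strong acid can ionise C9 next to the quaternary C10; acetate and lactone both invite nucleophiles. The real difficulty is twofold: the C9–C10 bond joins two fully substituted carbons inside a crowded triad, and C13 lies too far from that triad for ordinary steric induction, because the C17 methyl and the C1 methylene flank ring C almost symmetrically. The key step exploits the C6 oxygen para to C9 in ring B, together with the oxygen and the C11 carbon on C9: with C11 as a carbonyl this is the retron of a Diels–Alder reaction between a 2-silyloxydiene C7=C6–C5=C10 on ring A and the exocyclic C8=C9 enone of a ring C furanone.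

## Logic of the disconnections

**C6–O acyl bond and C6–H bond (26 → 25 → 24).** The acetate is removed and C6 is returned to a ketone. An axial 6β-alcohol is what hydride should give when it enters from the open α-face, and a C6 carbonyl makes C5 epimerisable, so the trans ring fusion can be reached by equilibration. This removes one stereocentre and one ester. The forward reduction of 24 must spare the lactone, and the acylation of 25 must use a weak base because the C13–O bond is β to the lactone carbonyl.

**O16–C15 bond, the C15 oxidation level and the C11/C12 hydrogens (24 → 23 → 21 → 20).** The lactone is opened to a C16 alcohol and a two-carbon arm whose C15 is masked as the inner alkene carbon of an allyl group; C11–C12 is returned to an enol triflate. The triflate is what the preceding step delivers for free, and an allyl group is a robust latent acetic acid. The base-sensitive β-alkoxy lactone then appears only four steps from the end, and C11 is deoxygenated without a sequence of its own. Forward, the silyl enol ether must be hydrolysed before ozone is used; the same acid step frees O16 and sets C5. Ozone must distinguish the allyl group from the enol triflate, and the hydrogenolysis must be buffered.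

**C13–C14 bond (20 → 17 → 16).** The bond is cut by a retro-[3,3] shift that returns the allyl group from C13 to C11, followed by removal of the allyl group from the C11 carbonyl. An external nucleophile cannot tell the two faces of C13 apart. C11, attached directly to C9, is differentiated: the axial C10 methyl and C1 sit on its C10 side and only H8 on its C8 side. A suprafacial shift then carries that information to C13. The C13 stereocentre and all of ring D vanish, leaving the planar furanone of 16. Forward, the allyl nucleophile must enter C11 from the C8 side, the rearrangement must be concerted, and C6 must stay masked as the silyl enol ether of 16 so that only one carbonyl is exposed.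

**C7–C8 and C9–C10 (16 → 4 + 15).** Both bonds of ring B that carry the stereotriad are cut in a retro-[4+2] step, which separates ring A from ring C. The C6 silyloxy group para to C9 and the C11 carbonyl on C9 make this the only cut that forms both fully substituted carbons at once and joins two fragments of equal size. Three stereocentres and one ring vanish, and each partner is achiral. Forward, a doubly hindered pairing must react with para regiochemistry, at the exocyclic alkene only, with the carbonyl exo and on one enantioface.

**C8=C9 (15 → 10 + 11).** The ethylidene group is cut by a retro-aldol condensation. C9 of 10 is the acidic carbon between the ring oxygen and the carbonyl, and the Z isomer is the thermodynamic one. Forward, the condensation must be run stepwise so that 15, a reactive acceptor, does not meet the enolate of 10.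

**O–C13 and C11–C12 (10 → 9 → 5 + 6).** The enol ether bond of the furanone is cut by a retro-cycloisomerisation to the hydroxy ynone 9, and the acyl–alkynyl bond is then cut to give an acetylide from 5 and the glycolic acid equivalent 6. Each cut follows the polarity of the ynone. Forward, the addition to 6 must stop at the ketone oxidation level, and the ring closure must be 5-endo onto the β-carbon.

**O–Si and C6–C7 (4 → 3 → 2 → 1).** The silyl group is removed to give the methyl ketone 3, whose methyl carbon C7 is cut from the aldehyde carbon of 1. Forward, enolisation must go to the methyl group only, which is secured because it carries the only α-hydrogens.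

## Other disconnections considered

**Alternative 1:** The cut is C5–C10 and C6–C7, which opens both carbocycles to the acyclic nitro dienone A1. In the forward key step a chiral primary amine converts the C9 ketone of A1 into a 2-aminodiene; C10 adds to the nitroalkene carbon C5 (ring A) and the nitronate carbon C6 then adds to C7 (ring B), giving the nitro decalone A2.
- In its favour: two rings and four stereocentres (C5, C6, C8, C10) would arise from an achiral chain in one catalytic, metal-free operation. The trans fusion would be set directly, and C8 sits beside a ketone where its methyl group can settle equatorial.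
- Against it here: the first bond joins a fully substituted enamine carbon to a neopentylic acceptor, and the amine must first condense with a ketone branched on both sides. A2 contains none of ring C. The C9 carbonyl would have to accept a carbon nucleophile from the β-side, past the axial C10 methyl and C1, to place the oxygen α. C13 would then be formed by closing the ether ring with no controlling element, and the nitro group would need a Nef reaction.
- Comparison: on structure the alternative is the better for rings A and B (C5 is set outright, where the chosen plan relies on equilibration) and the equal for C8. It is weaker for C9 and C13, which the chosen plan handles with ring C preformed and C11 as a relay. On mechanism both form the C10 quaternary carbon against similar crowding, so the risk is about equal. On step economy the alternative is linear and needs a separate campaign for C11–C16, so the convergent plan should be shorter.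

**Alternative 2:** The cut is C4–C5, which opens ring A to the homoprenyl-substituted spirolactone enol silane A3. In the forward key step HNTf2 protonates the trisubstituted alkene of A3, and the C4 cation is captured by C5 of the enol silane to give the keto spirolactone A4.
- In its favour: the crowded C4–C5 bond would form through a tertiary cation, which tolerates congestion better than a cycloaddition; on this single bond the alternative is the better. The C6 ketone is released directly, and no chiral catalyst is needed in the key step.
- Against it here: the enol silane is the more basic π-system, so protonation there (protodesilylation) competes with alkene protonation. Triflimide can ionise the tertiary C9–O bond. A3 already holds the C8–C9–C10 triad, so the hardest problem is only moved into the precursor. In A4, C13 is a carbonyl carbon, so C14 and C16 must both still be attached with control.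
- Comparison: on structure the chosen plan solves the triad in its key step and arrives with C16 and the C13 oxygen in place, whereas A4 has neither. On mechanism the cationic closure is the equal or the better in reliability of bond formation, but the less chemoselective with the groups present. On step economy it is longer before and after the key step.

**Alternative 3:** The cut is C8–C9, which opens ring B to the seco keto enone A5. In the forward key step SmI2 (divalent samarium) reduces A5 and couples the C9 ketyl carbon with the enone β-carbon C8 to give the hydroxy ketone A6.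
- In its favour: the ring fusion (C5, C10) is fixed beforehand in a simple cyclohexane. The tertiary C9 alcohol and the C8 methyl stereocentre are formed together under nearly neutral conditions, the 6-ketone is delivered unmasked, and the polarity is matched. For C5 and for mildness the alternative is the better.
- Against it here: the enone is reduced more easily than the neopentyl ketone, so plain enone reduction or dimerisation competes. The closure is 6-endo with respect to the alkene. The C8/C9 relationship rests on a transition-state preference that is hard to foresee next to C10. A6 carries C11–C13 as an open chain, so ring C and the C13 quaternary centre with both arms remain to be built without a controlling element.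
- Comparison: on structure it is equal for C10, better for C5, and weaker for ring C and C13. On mechanism it is milder than a Lewis-acid cycloaddition but less predictable at C8/C9 than suprafacial addition to a Z-alkene. On step economy A5 needs its own stereocontrolled synthesis and the endgame is longer, so the chosen plan should be shorter.

Key step: step 7

Remark: 5 (the silyl ether of propargyl alcohol) and 6 (the acetonide of glycolic acid) are taken as catalogue chemicals.

Remark: the geometry of 15 and the configuration of 16 were re-derived from the target and need no correction: the Z-alkene gives the 8α-methyl syn to O9, and the carbonyl-exo topology gives O9 anti to the C10 methyl. What is changed is the way C13 is built afterwards.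

Remark: the oxazaborolidine enantiomer that gives 16 is used in step 7; both antipodes of the catalyst are accessible.

## Route

Step 1
Reactants: 1 β-cyclocitral
Product: 2 1-(2,6,6-trimethylcyclohex-1-en-1-yl)ethan-1-ol (racemic)
Conditions: MeMgBr, THF, 0 °C → rt
Reagents that add atoms: methylmagnesium bromide, C[Mg]Br
Why: Grignard 1,2-addition to the hindered enal; the new carbinol centre is destroyed in step 2, so its configuration does not matter.

Step 2
Reactants: 2 1-(2,6,6-trimethylcyclohex-1-en-1-yl)ethan-1-ol
Product: 3 1-(2,6,6-trimethylcyclohex-1-en-1-yl)ethan-1-one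
Conditions: Dess–Martin periodinane, CH2Cl2, rt
Reagents that add atoms: none
Why: Dess–Martin oxidation of a secondary allylic alcohol under nearly neutral conditions; no stereocentre is involved.

Step 3
Reactants: 3 1-(2,6,6-trimethylcyclohex-1-en-1-yl)ethan-1-one
Product: 4 1-[1-(tert-butyldimethylsilyloxy)vinyl]-2,6,6-trimethylcyclohexene
Conditions: TBSOTf, Et3N, CH2Cl2, 0 °C
Reagents that add atoms: tert-butyldimethylsilyl triflate, CC(C)(C)[Si](C)(C)OS(=O)(=O)C(F)(F)F
Why: Soft enolisation and O-silylation of a methyl ketone; the acetyl group is twisted out of conjugation with the tetrasubstituted ring alkene, so only the methyl hydrogens are acidified and the cross-conjugated 2-silyloxydiene should result.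

Step 4
Reactants: 5 tert-butyldimethyl(prop-2-yn-1-yloxy)silane; 6 2,2-dimethyl-1,3-dioxolan-4-one
Product: 9 5-(tert-butyldimethylsilyloxy)-1-hydroxypent-3-yn-2-one, via lithium acetylide 7 (not isolated), via tetrahedral lithium alkoxide 8 (not isolated)
Conditions: n-BuLi, THF, −78 °C; then 6, −78 °C; AcOH, −78 °C → rt
Reagents that add atoms: none
Why: Acetylide addition to a lactone-type carbonyl; the tetrahedral alkoxide 8 persists at low temperature, which prevents a second addition, and on protonation it loses acetone to unveil the α'-hydroxy ynone.

Step 5
Reactants: 9 5-(tert-butyldimethylsilyloxy)-1-hydroxypent-3-yn-2-one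
Product: 10 5-[(tert-butyldimethylsilyloxy)methyl]furan-3(2H)-one
Conditions: Ph3PAuCl (5 mol%), AgOTf (5 mol%), toluene, rt
Reagents that add atoms: none
Why: Gold-catalysed cycloisomerisation of an α'-hydroxy ynone; the hydroxyl adds 5-endo-dig to the activated β-carbon of the ynone, giving the 3(2H)-furanone.

Step 6
Reactants: 10 5-[(tert-butyldimethylsilyloxy)methyl]furan-3(2H)-one; 11 acetaldehyde
Product: 15 (Z)-2-ethylidene-5-[(tert-butyldimethylsilyloxy)methyl]furan-3(2H)-one, via lithium furanolate 12 (not isolated), via lithium aldolate 13 (not isolated), via mesylate 14 (not isolated)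
Conditions: LiN(iPr)2, THF, −78 °C; 11; then MsCl, Et3N, −78 → 0 °C
Reagents that add atoms: none
Why: Aldol condensation run in stages: C2 is deprotonated to an aromatic 3-furanolate, which adds to the aldehyde, and mesylation followed by E1cB elimination gives the alkylidene. The Z isomer, with the methyl group beside the ring oxygen and away from the carbonyl oxygen, is the thermodynamic one, as in aurones.

Step 7
Reactants: 4 1-[1-(tert-butyldimethylsilyloxy)vinyl]-2,6,6-trimethylcyclohexene; 15 (Z)-2-ethylidene-5-[(tert-butyldimethylsilyloxy)methyl]furan-3(2H)-one
Product: 16 (8βH)-6,16-bis(tert-butyldimethylsilyloxy)-9α,13-epoxy-14,15-dinorlabda-5,12-dien-11-one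
Conditions: B-(o-tolyl)oxazaborolidine from α,α-diphenylprolinol (20 mol%, enantiomer as required for 16), HNTf2 (18 mol%), 4 (1.5 equiv), CH2Cl2, −78 → −40 °C; Et3N quench
Reagents that add atoms: none
Why: Diels–Alder reaction under cationic oxazaborolidine catalysis: the protonated catalyst binds the C11 carbonyl (the basic vinylogous-ester oxygen), and the silyloxy-activated terminus C7 bonds to the β-carbon C8 slightly ahead of the C10–C9 bond in an asynchronous concerted [4+2] addition. The closest known reaction type is the oxazaborolidinium-catalysed cycloaddition of 2-silyloxydienes with enones, together with the spiro-annulation of aurone-type 2-alkylidenefuran-3-ones; 1-vinyl-2,6,6-trimethylcyclohexenes are established dienes for a C10 quaternary carbon. Ring B is closed by addition that is suprafacial on both partners, which annulates it onto ring A and makes C9 the spiro atom of ring C. C8: the Z geometry of 15 is carried over, so the methyl group ends syn to the ring oxygen. C9 and C10: the topology with the carbonyl exo and the ring oxygen endo is expected because the space under the diene is crowded by the C4 methyl groups and the silyloxy group, and it places O9 anti to the C10 methyl group. Absolute configuration: the catalyst covers one face of the bound dienophile, and the catalyst enantiomer is chosen to leave the required face open. Regiochemistry (C6 oxygen para to C9) follows from the silyloxy group, and reaction at the exocyclic alkene only follows from the fully substituted, donor-bearing C13 of the ring alkene. The adduct keeps C6 masked as a hindered silyl enol ether, which the next two steps require.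

Step 8
Reactants: 16 (8βH)-6,16-bis(tert-butyldimethylsilyloxy)-9α,13-epoxy-14,15-dinorlabda-5,12-dien-11-one
Product: 17 (8βH)-11-allyl-6,16-bis(tert-butyldimethylsilyloxy)-9α,13-epoxy-14,15-dinorlabda-5,12-dien-11-ol (allyl on the C8 side of ring C)
Conditions: CH2=CHCH2MgBr, THF, −78 °C; pH 7 buffer
Reagents that add atoms: allylmagnesium bromide, C=CC[Mg]Br
Why: Grignard 1,2-addition to the vinylogous-ester carbonyl, the only free carbonyl group. The C10 side of C11 is blocked by the axial C10 methyl group and C1, while the C8 side offers only H8, so the allyl group should enter from the C8 side and the hydroxyl end on the C10 side.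

Step 9
Reactants: 17 (8βH)-11-allyl-6,16-bis(tert-butyldimethylsilyloxy)-9α,13-epoxy-14,15-dinorlabda-5,12-dien-11-ol
Product: 20 (8βH)-13-allyl-6,16-bis(tert-butyldimethylsilyloxy)-9α,13-epoxy-14,15-dinorlabda-5,11-dien-11-yl trifluoromethanesulfonate (allyl on the C8 side of ring C), via potassium alkoxide 18 (not isolated), via potassium enolate 19 (not isolated)
Conditions: KH, 18-crown-6, THF, 0 °C → rt; then PhNTf2, −78 °C → rt
Reagents that add atoms: N-phenylbis(trifluoromethanesulfonimide), O=S(=O)(N(c1ccccc1)S(=O)(=O)C(F)(F)F)C(F)(F)F
Why: Anionic oxy-Cope rearrangement: the allyl group moves suprafacially from C11 to C13 and arrives on the same face of ring C, which sets C13 with the new CH2 arm toward C8 and the CH2OSi arm toward C10. The enolate is formed regiospecifically and is trapped as the enol triflate. It should not eliminate, because the C13–O bond lies in the nodal plane of the enolate π-system.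

Step 10
Reactants: 20 (8βH)-13-allyl-6,16-bis(tert-butyldimethylsilyloxy)-9α,13-epoxy-14,15-dinorlabda-5,11-dien-11-yl trifluoromethanesulfonate
Product: 21 (5α,8βH)-13-allyl-9α,13-epoxy-16-hydroxy-6-oxo-14,15-dinorlabd-11-en-11-yl trifluoromethanesulfonate
Conditions: 3 M HCl (aq), THF, rt
Reagents that add atoms: none
Why: Acid hydrolysis of the silyl enol ether and of the primary silyl ether in one operation; the enol triflate is inert to aqueous acid. C5 is set under thermodynamic control by acid-catalysed enolisation of the C6 ketone, the trans-fused (5α-H) decalone being the stable isomer.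

Step 11
Reactants: 21 (5α,8βH)-13-allyl-9α,13-epoxy-16-hydroxy-6-oxo-14,15-dinorlabd-11-en-11-yl trifluoromethanesulfonate
Product: 23 (5α,8βH)-9α,13-epoxy-6-oxo-11-(trifluoromethylsulfonyloxy)labd-11-en-15-oic acid 15,16-lactone, via lactol 22 (not isolated)
Conditions: O3, CH2Cl2/MeOH, −78 °C; Me2S, → rt; then TEMPO (10 mol%), PhI(OAc)2, CH2Cl2, rt
Reagents that add atoms: ozone, [O-][O+]=O
Why: Ozonolysis of the only electron-rich alkene (the enol triflate is deactivated) gives the C15 aldehyde, which closes onto the C16 hydroxyl as a five-membered lactol. Oxoammonium oxidation of the lactol then gives the γ-lactone without touching the ketone.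

Step 12
Reactants: 23 (5α,8βH)-9α,13-epoxy-6-oxo-11-(trifluoromethylsulfonyloxy)labd-11-en-15-oic acid 15,16-lactone
Product: 24 (5α,8βH,13S)-9α,13-epoxy-6-oxolabdan-15-oic acid 15,16-lactone
Conditions: H2 (1 atm), PtO2, NaHCO3, EtOAc, rt
Reagents that add atoms: none
Why: Hydrogenolysis of the enol triflate with saturation of C11–C12, a known way to take a ketone to a methylene group through its enol triflate. No stereocentre is created, and the bicarbonate captures the triflic acid before it can ionise the tertiary ethers.

Step 13
Reactants: 24 (5α,8βH,13S)-9α,13-epoxy-6-oxolabdan-15-oic acid 15,16-lactone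
Product: 25 (5α,8βH,13S)-9α,13-epoxy-6β-hydroxylabdan-15-oic acid 15,16-lactone
Conditions: NaBH4, MeOH/THF, 0 °C
Reagents that add atoms: none
Why: Hydride reduction of the hindered ketone; the β-face of C6 is closed by the syn-axial C10 and C4β methyl groups, so hydride should enter from the α-face and give the axial 6β-alcohol. The γ-lactone is reduced much more slowly under these conditions.

Step 14
Reactants: 25 (5α,8βH,13S)-9α,13-epoxy-6β-hydroxylabdan-15-oic acid 15,16-lactone
Product: 26 target
Conditions: Ac2O, DMAP (cat.), pyridine, 40 °C
Reagents that add atoms: acetic anhydride, CC(=O)OC(C)=O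
Why: DMAP-catalysed acylation of a hindered axial secondary alcohol; the amine bases are too weak to deprotonate the lactone, so the β-alkoxy lactone should not open.

## Compound list

1 | β-cyclocitral | CC1=C(C=O)C(C)(C)CCC1 | starting material
2 | 1-(2,6,6-trimethylcyclohex-1-en-1-yl)ethan-1-ol (racemic) | CC(O)C1=C(C)CCCC1(C)C | intermediate
3 | 1-(2,6,6-trimethylcyclohex-1-en-1-yl)ethan-1-one | CC(=O)C1=C(C)CCCC1(C)C | intermediate
4 | 1-[1-(tert-butyldimethylsilyloxy)vinyl]-2,6,6-trimethylcyclohexene | C=C(O[Si](C)(C)C(C)(C)C)C1=C(C)CCCC1(C)C | intermediate
5 | tert-butyldimethyl(prop-2-yn-1-yloxy)silane | C#CCO[Si](C)(C)C(C)(C)C | starting material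
6 | 2,2-dimethyl-1,3-dioxolan-4-one | CC1(C)OCC(=O)O1 | starting material
7 | lithium acetylide of 5 | [Li]C#CCO[Si](C)(C)C(C)(C)C | intermediate
8 | lithium 4-[3-(tert-butyldimethylsilyloxy)prop-1-yn-1-yl]-2,2-dimethyl-1,3-dioxolan-4-olate (racemic) | CC1(C)OCC(O[Li])(C#CCO[Si](C)(C)C(C)(C)C)O1 | intermediate
9 | 5-(tert-butyldimethylsilyloxy)-1-hydroxypent-3-yn-2-one | OCC(=O)C#CCO[Si](C)(C)C(C)(C)C | intermediate
10 | 5-[(tert-butyldimethylsilyloxy)methyl]furan-3(2H)-one | O=C1COC(CO[Si](C)(C)C(C)(C)C)=C1 | intermediate
11 | acetaldehyde | CC=O | starting material
12 | lithium 5-[(tert-butyldimethylsilyloxy)methyl]furan-3-olate | [Li]Oc1coc(CO[Si](C)(C)C(C)(C)C)c1 | intermediate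
13 | lithium alkoxide of 2-(1-hydroxyethyl)-5-[(tert-butyldimethylsilyloxy)methyl]furan-3(2H)-one (mixture of diastereomers) | CC(O[Li])C1OC(CO[Si](C)(C)C(C)(C)C)=CC1=O | intermediate
14 | 1-{5-[(tert-butyldimethylsilyloxy)methyl]-3-oxo-2,3-dihydrofuran-2-yl}ethyl methanesulfonate (mixture of diastereomers) | CC(OS(C)(=O)=O)C1OC(CO[Si](C)(C)C(C)(C)C)=CC1=O | intermediate
15 | (Z)-2-ethylidene-5-[(tert-butyldimethylsilyloxy)methyl]furan-3(2H)-one | C/C=C1\OC(CO[Si](C)(C)C(C)(C)C)=CC1=O | intermediate
16 | (8βH)-6,16-bis(tert-butyldimethylsilyloxy)-9α,13-epoxy-14,15-dinorlabda-5,12-dien-11-one (10β-methyl, 9α-oxygen, 8α-methyl) | CC(C)(C)[Si](C)(C)OC1=C2C(C)(C)CCC[C@]2(C)[C@]3(OC(CO[Si](C)(C)C(C)(C)C)=CC3=O)[C@H](C)C1 | intermediate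
17 | (8βH)-11-allyl-6,16-bis(tert-butyldimethylsilyloxy)-9α,13-epoxy-14,15-dinorlabda-5,12-dien-11-ol, allyl on the ring C face toward C8, hydroxyl on the face toward C10 | CC(C)(C)[Si](C)(C)OC1=C2C(C)(C)CCC[C@]2(C)[C@]3(OC(CO[Si](C)(C)C(C)(C)C)=C[C@]3(O)CC=C)[C@H](C)C1 | intermediate
18 | potassium alkoxide of 17 | CC(C)(C)[Si](C)(C)OC1=C2C(C)(C)CCC[C@]2(C)[C@]3(OC(CO[Si](C)(C)C(C)(C)C)=C[C@]3(O[K])CC=C)[C@H](C)C1 | intermediate
19 | potassium (8βH)-13-allyl-6,16-bis(tert-butyldimethylsilyloxy)-9α,13-epoxy-14,15-dinorlabda-5,11-dien-11-olate, allyl toward C8, CH2OSi toward C10 | CC(C)(C)[Si](C)(C)OC1=C2C(C)(C)CCC[C@]2(C)[C@]3(O[C@](CO[Si](C)(C)C(C)(C)C)(CC=C)C=C3O[K])[C@H](C)C1 | intermediate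
20 | (8βH)-13-allyl-6,16-bis(tert-butyldimethylsilyloxy)-9α,13-epoxy-14,15-dinorlabda-5,11-dien-11-yl trifluoromethanesulfonate, allyl toward C8 | CC(C)(C)[Si](C)(C)OC1=C2C(C)(C)CCC[C@]2(C)[C@]3(O[C@](CO[Si](C)(C)C(C)(C)C)(CC=C)C=C3OS(=O)(=O)C(F)(F)F)[C@H](C)C1 | intermediate
21 | (5α,8βH)-13-allyl-9α,13-epoxy-16-hydroxy-6-oxo-14,15-dinorlabd-11-en-11-yl trifluoromethanesulfonate, allyl toward C8 | O=C1C[C@@H](C)[C@]2(C(OS(=O)(=O)C(F)(F)F)=C[C@@](CO)(CC=C)O2)[C@@]2(C)CCCC(C)(C)[C@H]12 | intermediate
22 | (5α,8βH)-9α,13:15,16-diepoxy-15-hydroxy-6-oxolabd-11-en-11-yl trifluoromethanesulfonate (lactol, both anomers) | O=C1C[C@@H](C)[C@]2(C(OS(=O)(=O)C(F)(F)F)=C[C@]3(COC(O)C3)O2)[C@@]2(C)CCCC(C)(C)[C@H]12 | intermediate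
23 | (5α,8βH)-9α,13-epoxy-6-oxo-11-(trifluoromethylsulfonyloxy)labd-11-en-15-oic acid 15,16-lactone (CH2C(=O) arm toward C8) | O=C1C[C@@H](C)[C@]2(C(OS(=O)(=O)C(F)(F)F)=C[C@]3(COC(=O)C3)O2)[C@@]2(C)CCCC(C)(C)[C@H]12 | intermediate
24 | (5α,8βH,13S)-9α,13-epoxy-6-oxolabdan-15-oic acid 15,16-lactone | O=C1C[C@@H](C)[C@]2(CC[C@]3(COC(=O)C3)O2)[C@@]2(C)CCCC(C)(C)[C@H]12 | intermediate
25 | (5α,8βH,13S)-9α,13-epoxy-6β-hydroxylabdan-15-oic acid 15,16-lactone | O[C@@H]1C[C@@H](C)[C@]2(CC[C@]3(COC(=O)C3)O2)[C@@]2(C)CCCC(C)(C)[C@H]12 | intermediate
26 | (5S,6R,8R,9R,10S,13S)-6β-acetoxy-9α,13-epoxylabdan-15-oic acid 15,16-lactone | CC(=O)O[C@@H]1C[C@@H](C)[C@]2(CC[C@]3(COC(=O)C3)O2)[C@@]2(C)CCCC(C)(C)[C@H]12 | target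

## Step count and least certain steps

Total: 14 steps. Longest linear sequence: 11 steps (steps 4–14 from 5 and 6; the branch from 1 is equally long through steps 1–3 and 7–14).

**Step 7 (key step).** Two things are most likely to go wrong. First, the reaction may take a stepwise course: after the C7–C8 bond has formed, the silyl group can shift to the furanolate oxygen, the sequence then stalls before the congested C9–C10 bond closes, or it closes after bond rotation with loss of the Z-derived C8/C9 relationship. Second, enantioface discrimination may be poor, because the α-carbon of the reacting alkene has no hydrogen for a second contact with the catalyst, and silyl triflimide formed in the flask can act as an achiral catalyst. The fallback accepts the stepwise course and uses known Mukaiyama–Michael chemistry. It sets out from 4 and 15: a Lewis-acid-promoted Mukaiyama–Michael addition at C8 followed by aqueous work-up should give the (R)-configured keto furanone 2-[4-oxo-4-(2,6,6-trimethylcyclohex-1-en-1-yl)butan-2-yl]-5-[(tert-butyldimethylsilyloxy)methyl]furan-3(2H)-one F1. Silylation with TBSOTf and Et3N converts it into the 3-silyloxyfuran F2. Catalytic HNTf2 at low temperature should then close C9 onto the enone carbon C10 in an intramolecular Mukaiyama–Michael reaction with transfer of the silyl group to O6, which comes back to the route at 16. In this variant the C9/C10 relationship rests on the cyclic transition state and no longer on the alkene geometry.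

**Step 9.** The potassium alkoxide may fragment by retro-allylation into 16 and an allyl anion; recombination would be unselective and would erase the stereochemical relay to C13. The fallback adds the allyl group directly at C13 and sets out from 16. TMSOTf converts the furanone into a silyloxy-substituted oxocarbenium ion, which CH2=CHCH2SnBu3 should attack at C13 to give the trimethylsilyl enol ether F3. MeLi cleaves only this unhindered trimethylsilyl enol ether, and PhNTf2 traps the lithium enolate, which comes back to the route at 20. C13 then depends on the small steric bias of the substrate, and the epimers would have to be separated.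

**Step 8.** Facial selectivity at C11 may be lower than predicted, or opposite to it, because allylmagnesium reagents react very fast and discriminate poorly; the labile tertiary allylic alcohol may also ionise on work-up. If entry from the C10 side dominates, the relay is changed from carbon to oxygen, since hydride would then also enter from the C10 side and leave the oxygen on the C8 side. The fallback sets out from 16:
- iBu2AlH 1,2-reduction gives the allylic alcohol F4 (hydroxyl on the C8 side).
- Ac2O in pyridine gives the acetate F5.
- LiN(iPr)2 and TBSCl give the silyl ketene acetal F6 (not isolated), which on warming undergoes an Ireland–Claisen rearrangement to the silyl ester F7 with C14 delivered to the C8 face of C13.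
- H2 over Pd on carbon saturates C11–C12 to give F8.
- 3 M HCl in THF removes the three silyl groups, sets C5 and closes the lactone, which comes back to the route at 24.

If the selectivity is merely low, the epimers of 17 are separated before step 9.

**Step 12.** The alkene may be saturated before the C–O bond is cleaved, which would leave a secondary alkyl triflate that ionises next to C9; the crowded C11=C12 bond may also resist reduction. The fallback separates the two events and sets out from 23. Pd(OAc)2, PPh3, HCO2H and Bu3N should reduce the enol triflate to the 2,5-dihydrofuran (5α,8βH)-9α,13-epoxy-6-oxolabd-11-en-15-oic acid 15,16-lactone F9, and diimide or H2 over Pd on carbon then comes back to the route at 24.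

**Step 5.** The 2-unsubstituted furanone is both acidic and nucleophilic at C2 and may self-condense, and adventitious triflic acid from the silver salt may remove the silyl ether. The fallback is the amine-mediated ring closure and sets out from 9. Et2NH adds to the ynone to give the enaminone 4-(diethylamino)-5-(tert-butyldimethylsilyloxy)-1-hydroxypent-3-en-2-one F10, and dilute aqueous AcOH closes the ring with loss of the amine, which comes back to the route at 10.

## Further compounds

F1 | step 7 | 2-[(2R)-4-oxo-4-(2,6,6-trimethylcyclohex-1-en-1-yl)butan-2-yl]-5-[(tert-butyldimethylsilyloxy)methyl]furan-3(2H)-one (C2 of the furanone epimerisable) | C[C@H](CC(=O)C1=C(C)CCCC1(C)C)C1OC(CO[Si](C)(C)C(C)(C)C)=CC1=O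
F2 | step 7 | 3-(tert-butyldimethylsilyloxy)-5-[(tert-butyldimethylsilyloxy)methyl]-2-[(2R)-4-oxo-4-(2,6,6-trimethylcyclohex-1-en-1-yl)butan-2-yl]furan | C[C@H](CC(=O)C1=C(C)CCCC1(C)C)c1oc(CO[Si](C)(C)C(C)(C)C)cc1O[Si](C)(C)C(C)(C)C
F3 | step 9 | (8βH)-13-allyl-6,16-bis(tert-butyldimethylsilyloxy)-9α,13-epoxy-11-(trimethylsilyloxy)-14,15-dinorlabda-5,11-diene, allyl toward C8 | CC(C)(C)[Si](C)(C)OC1=C2C(C)(C)CCC[C@]2(C)[C@]3(O[C@](CO[Si](C)(C)C(C)(C)C)(CC=C)C=C3O[Si](C)(C)C)[C@H](C)C1
F4 | step 8 | (8βH)-6,16-bis(tert-butyldimethylsilyloxy)-9α,13-epoxy-14,15-dinorlabda-5,12-dien-11-ol, hydroxyl on the ring C face toward C8 | CC(C)(C)[Si](C)(C)OC1=C2C(C)(C)CCC[C@]2(C)[C@]3(OC(CO[Si](C)(C)C(C)(C)C)=C[C@@H]3O)[C@H](C)C1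
F5 | step 8 | acetate of F4 | CC(C)(C)[Si](C)(C)OC1=C2C(C)(C)CCC[C@]2(C)[C@]3(OC(CO[Si](C)(C)C(C)(C)C)=C[C@@H]3OC(C)=O)[C@H](C)C1
F6 | step 8 | O-silyl ketene acetal of F5 | CC(C)(C)[Si](C)(C)OC1=C2C(C)(C)CCC[C@]2(C)[C@]3(OC(CO[Si](C)(C)C(C)(C)C)=C[C@@H]3OC(=C)O[Si](C)(C)C(C)(C)C)[C@H](C)C1
F7 | step 8 | tert-butyldimethylsilyl (8βH)-6,16-bis(tert-butyldimethylsilyloxy)-9α,13-epoxylabda-5,11-dien-15-oate, C14 toward C8 | CC(C)(C)[Si](C)(C)OC1=C2C(C)(C)CCC[C@]2(C)[C@]3(O[C@](CO[Si](C)(C)C(C)(C)C)(CC(=O)O[Si](C)(C)C(C)(C)C)C=C3)[C@H](C)C1
F8 | step 8 | tert-butyldimethylsilyl (8βH)-6,16-bis(tert-butyldimethylsilyloxy)-9α,13-epoxylabd-5-en-15-oate, C14 toward C8 | CC(C)(C)[Si](C)(C)OC1=C2C(C)(C)CCC[C@]2(C)[C@]3(O[C@](CO[Si](C)(C)C(C)(C)C)(CC(=O)O[Si](C)(C)C(C)(C)C)CC3)[C@H](C)C1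
F9 | step 12 | (5α,8βH)-9α,13-epoxy-6-oxolabd-11-en-15-oic acid 15,16-lactone | O=C1C[C@@H](C)[C@]2(C=C[C@]3(COC(=O)C3)O2)[C@@]2(C)CCCC(C)(C)[C@H]12
F10 | step 5 | 4-(diethylamino)-5-(tert-butyldimethylsilyloxy)-1-hydroxypent-3-en-2-one | CCN(CC)C(CO[Si](C)(C)C(C)(C)C)=CC(=O)CO
A1 | alternative 1 | (E)-2,4,8,8-tetramethyl-10-nitrodeca-1,9-dien-3-one | C=C(C)C(=O)C(C)CCCC(C)(C)/C=C/[N+](=O)[O-]
A2 | alternative 1 | 4,4,8α,10β-tetramethyl-6α-nitro-trans-decalin-9-one (labdane numbering) | [O-][N+](=O)[C@H]1C[C@@H](C)C(=O)[C@@]2(C)CCCC(C)(C)[C@H]12
A3 | alternative 2 | 6-(tert-butyldimethylsilyloxy)-8α,10β-dimethyl-10α-(4-methylpent-3-en-1-yl)cyclohex-5-ene-9-spiro-γ-lactone (labdane numbering, ring oxygen α) | CC(C)(C)[Si](C)(C)OC1=C[C@](C)(CCC=C(C)C)[C@@]2(CCC(=O)O2)[C@H](C)C1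
A4 | alternative 2 | tricyclic 6-keto-9α,13-spirolactone with C13 as lactone carbonyl | O=C1C[C@@H](C)[C@]2(CCC(=O)O2)[C@@]2(C)CCCC(C)(C)[C@H]12
A5 | alternative 3 | 8,9-seco keto enone: (E)-1-{(1S,2S)-2-[4-(tert-butyldimethylsilyloxy)butanoyl]-2,6,6-trimethylcyclohexyl}but-2-en-1-one | C/C=C/C(=O)[C@H]1C(C)(C)CCC[C@]1(C)C(=O)CCCO[Si](C)(C)C(C)(C)C
A6 | alternative 3 | 9α-hydroxy-8α-methyl-9β-(3-silyloxypropyl)-4,4,10-trimethyl-trans-decalin-6-one | O=C1C[C@@H](C)[C@](O)(CCCO[Si](C)(C)C(C)(C)C)[C@@]2(C)CCCC(C)(C)[C@H]12
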